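The pyrrole ring is cut at C3–C4 and N1–C5. What remains on one side, N1, C2 with its methyl ester and C3 with its indol-3-yl ring, is a dehydrotryptophan. C4 with the second indole and C5 are the two carbons of an alkyne. One palladium-catalysed heteroannulation joins the two, forming both bonds and the pyrrole in a single operation. Its precursor is a β-bromo-dehydrotryptophan Boc-carbamate with bromine cis to nitrogen, paired with an N-tosyl-3-(silylethynyl)indole. Silicon steers the insertion, lands on C5 and is later exchanged for acetyl by ipso-acylation. The tosyl groups keep both indoles silent until a final methanolysis.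

Key step: step 6

Remark: pyrrole atoms are numbered N1, C2 (ester), C3, C4, C5 (acetyl). The target is achiral, so the only stereochemical element in the route is alkene geometry. In the bromide, Z means that Br and the carbamate N share a side, so the indolyl group must change sides during the bromination.

Step 1
Reactants: 1 indole-3-carboxaldehyde
Product: 2 1-tosylindole-3-carboxaldehyde
Conditions: TsCl, Et3N, DMAP (cat.), CH2Cl2, 0 °C to rt
Reagents that add atoms: p-toluenesulfonyl chloride, Cc1ccc(cc1)S(=O)(=O)Cl
Why: DMAP-catalysed N-sulfonylation of the acidified N–H of a 3-formylindole is routine, and the sulfonyl group makes the indole ring electron-poor enough to stay inert in steps 3 and 7.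

Step 2
Reactants: 2 1-tosylindole-3-carboxaldehyde; 3 methyl 2-(tert-butoxycarbonylamino)-2-(dimethoxyphosphoryl)acetate
Product: 4 methyl (Z)-2-(tert-butoxycarbonylamino)-3-(1-tosylindol-3-yl)acrylate
Conditions: DBU, CH2Cl2, 0 °C to rt
Reagents that add atoms: none
Why: Horner–Wadsworth–Emmons olefination of aryl aldehydes with this phosphonoglycinate and an amidine base reliably gives the dehydroamino ester with the aryl group cis to nitrogen, and either alkene isomer would serve because step 3 passes through an sp3 carbon.

Step 3
Reactants: 4 methyl (Z)-2-(tert-butoxycarbonylamino)-3-(1-tosylindol-3-yl)acrylate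
Product: 6 methyl (Z)-3-bromo-2-(tert-butoxycarbonylamino)-3-(1-tosylindol-3-yl)acrylate, via bromo imine 5 (not isolated)
Conditions: NBS (1.05 equiv), CH2Cl2, 0 °C to rt, dark; then DABCO, rt
Reagents that add atoms: N-bromosuccinimide, O=C1CCC(=O)N1Br
Why: Electrophilic bromination of the enamide β-carbon gives the N-acylimine 5, whose former alkene carbon is sp3 and rotates freely, and the amine-catalysed imine-to-enamide tautomerisation of such bromo imines is known to deliver mainly the isomer with bromine cis to the acylamino nitrogen, the minor isomer being removable on silica gel and the N-sulfonylindole being too electron-poor to compete for NBS.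

Step 4
Reactants: 7 indole
Product: 9 3-iodo-1-tosylindole, via 3-iodoindole 8 (not isolated)
Conditions: I2, KOH (powdered, excess), DMF, rt; then TsCl, 0 °C to rt
Reagents that add atoms: iodine, [I][I]; p-toluenesulfonyl chloride, Cc1ccc(cc1)S(=O)(=O)Cl
Why: Electrophilic C3 iodination of the indolyl anion followed by N-sulfonylation in the same KOH/DMF medium avoids isolating the light- and acid-sensitive 8 and gives a stable, crystalline iodide.

Step 5
Reactants: 9 3-iodo-1-tosylindole; 10 trimethylsilylacetylene
Product: 11 1-tosyl-3-(trimethylsilylethynyl)indole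
Conditions: PdCl2(PPh3)2 (cat.), CuI (cat.), Et3N, THF, rt to 40 °C
Reagents that add atoms: none
Why: Sonogashira coupling of an electron-poor heteroaryl iodide with a terminal alkyne runs near room temperature, and the alkynyl C–Si bond is untouched by the amine base.

Step 6
Reactants: 6 methyl (Z)-3-bromo-2-(tert-butoxycarbonylamino)-3-(1-tosylindol-3-yl)acrylate; 11 1-tosyl-3-(trimethylsilylethynyl)indole (1.5 equiv)
Product: 12 methyl 1-(tert-butoxycarbonyl)-3,4-bis(1-tosylindol-3-yl)-5-(trimethylsilyl)pyrrole-2-carboxylate
Conditions: Pd(OAc)2 (10 mol %), PPh3 (20 mol %), LiCl (1 equiv), Na2CO3 (3 equiv), dry DMF, 100 °C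
Reagents that add atoms: none
Why: Zerovalent palladium, generated from Pd(OAc)2 and PPh3, adds oxidatively to the electron-poor vinyl C–Br bond of 6 with retention of geometry, and the resulting vinyl complex of divalent palladium carbopalladates alkyne 11 in a syn fashion. The closest known reaction type is the Larock heteroannulation, already established for 2-(acylamino)-3-haloacrylates with internal alkynes as a route to pyrrole-2-carboxylates, and 6 differs only in carrying an aryl group on the halogen-bearing carbon. The one new ring, the pyrrole, closes when the carbonate-deprotonated carbamate nitrogen displaces halide on palladium to form a six-membered azapalladacycle (Pd, C5, C4, C3, C2, N1), which collapses by C–N reductive elimination, a formal [3+2] union of N1–C2–C3 with C4–C5. No stereocentre is created. The insertion must be regioselective, and this is secured by the bulky trimethylsilyl group, which prefers the alkyne carbon that becomes bonded to the metal (the longer bond), so that the new C–C bond forms at the indolyl-bearing carbon (C4) and silicon ends on C5 next to nitrogen. Closure through nitrogen rather than through the ester oxygen is secured by the Z geometry of 6, which holds the carbamate and not the ester beside palladium, while the tosyl groups remove both indole N–H sites from competition.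

Step 7
Reactants: 12 methyl 1-(tert-butoxycarbonyl)-3,4-bis(1-tosylindol-3-yl)-5-(trimethylsilyl)pyrrole-2-carboxylate
Product: 14 methyl 5-acetyl-3,4-bis(1-tosylindol-3-yl)-1H-pyrrole-2-carboxylate, via Boc-free silylpyrrole 13 (not isolated)
Conditions: AcCl (1.5 equiv), AlCl3 (4 equiv, premixed with AcCl), CH2Cl2, 0 °C to rt
Reagents that add atoms: acetyl chloride, CC(=O)Cl
Why: In this Friedel–Crafts ipso-acyldesilylation AlCl3 first strips the Boc group to expose the more nucleophilic N–H pyrrole 13, the acylium ion then attacks C5, the only pyrrole carbon without a carbon substituent and the one whose σ-complex enjoys β-silicon stabilisation, and chloride removes silicon, while the N-sulfonylindoles are deactivated and any protodesilylated material is acetylated at the same carbon.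

Step 8
Reactants: 14 methyl 5-acetyl-3,4-bis(1-tosylindol-3-yl)-1H-pyrrole-2-carboxylate
Product: 15 methyl 5-acetyl-3,4-di(1H-indol-3-yl)-1H-pyrrole-2-carboxylate (target)
Conditions: Cs2CO3 (6 equiv), THF–MeOH (2:1), rt to 60 °C
Reagents that add atoms: none
Why: Nucleophilic N-desulfonylation of N-tosylindoles by methoxide formed from Cs2CO3 in methanol expels the stabilised indolide, methanol makes ester exchange degenerate, and the pyrrole, present as its anion, shields both of its acyl groups from attack.

Compound list
1 | indole-3-carboxaldehyde | O=Cc1c[nH]c2ccccc12 | starting material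
2 | 1-tosylindole-3-carboxaldehyde | Cc1ccc(cc1)S(=O)(=O)n1cc(C=O)c2ccccc12 | intermediate
3 | methyl 2-(tert-butoxycarbonylamino)-2-(dimethoxyphosphoryl)acetate | COC(=O)C(NC(=O)OC(C)(C)C)P(=O)(OC)OC | starting material
4 | methyl (Z)-2-(tert-butoxycarbonylamino)-3-(1-tosylindol-3-yl)acrylate (indolyl cis to N) | COC(=O)/C(NC(=O)OC(C)(C)C)=C/c1cn(S(=O)(=O)c2ccc(C)cc2)c2ccccc12 | intermediate
5 | methyl 3-bromo-2-(tert-butoxycarbonylimino)-3-(1-tosylindol-3-yl)propanoate (racemic, not isolated) | COC(=O)C(=NC(=O)OC(C)(C)C)C(Br)c1cn(S(=O)(=O)c2ccc(C)cc2)c2ccccc12 | intermediate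
6 | methyl (Z)-3-bromo-2-(tert-butoxycarbonylamino)-3-(1-tosylindol-3-yl)acrylate (Br cis to N) | COC(=O)/C(NC(=O)OC(C)(C)C)=C(/Br)c1cn(S(=O)(=O)c2ccc(C)cc2)c2ccccc12 | intermediate
7 | indole | c1ccc2[nH]ccc2c1 | starting material
8 | 3-iodoindole (not isolated) | Ic1c[nH]c2ccccc12 | intermediate
9 | 3-iodo-1-tosylindole | Cc1ccc(cc1)S(=O)(=O)n1cc(I)c2ccccc12 | intermediate
10 | trimethylsilylacetylene | C#C[Si](C)(C)C | starting material
11 | 1-tosyl-3-(trimethylsilylethynyl)indole | C[Si](C)(C)C#Cc1cn(S(=O)(=O)c2ccc(C)cc2)c2ccccc12 | intermediate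
12 | methyl 1-(tert-butoxycarbonyl)-3,4-bis(1-tosylindol-3-yl)-5-(trimethylsilyl)pyrrole-2-carboxylate | COC(=O)c1n(C(=O)OC(C)(C)C)c([Si](C)(C)C)c(-c2cn(S(=O)(=O)c3ccc(C)cc3)c3ccccc23)c1-c1cn(S(=O)(=O)c2ccc(C)cc2)c2ccccc12 | intermediate
13 | methyl 3,4-bis(1-tosylindol-3-yl)-5-(trimethylsilyl)-1H-pyrrole-2-carboxylate (not isolated) | COC(=O)c1[nH]c([Si](C)(C)C)c(-c2cn(S(=O)(=O)c3ccc(C)cc3)c3ccccc23)c1-c1cn(S(=O)(=O)c2ccc(C)cc2)c2ccccc12 | intermediate
14 | methyl 5-acetyl-3,4-bis(1-tosylindol-3-yl)-1H-pyrrole-2-carboxylate | COC(=O)c1[nH]c(C(C)=O)c(-c2cn(S(=O)(=O)c3ccc(C)cc3)c3ccccc23)c1-c1cn(S(=O)(=O)c2ccc(C)cc2)c2ccccc12 | intermediate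
15 | methyl 5-acetyl-3,4-di(1H-indol-3-yl)-1H-pyrrole-2-carboxylate | COC(=O)c1[nH]c(C(C)=O)c(-c2c[nH]c3ccccc23)c1-c1c[nH]c2ccccc12 | target

Total step count: 8 (bromide arm 3 steps, alkyne arm 2 steps, then 3 common steps).
Longest linear sequence: 6 steps (steps 1, 2, 3, 6, 7, 8, from indole-3-carboxaldehyde).

Steps most likely to fail

Step 6. Oxidative addition and, above all, alkyne insertion occur at a vinyl carbon that is fully substituted and flanked by a bulky sulfonylindole. Both may be too slow at temperatures that the Boc group and the alkynyl C–Si bond tolerate. Palladation of an indole C2–H may also outrun N–Pd bond formation.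

The fallback gives up the annulation and attaches both indoles to a ready-made pyrrole by Suzuki–Miyaura coupling. It sets out from 9 and comes back at 14. Miyaura borylation of 9 (B2pin2, PdCl2(dppf), KOAc, dioxane, 80 °C) should give 1-tosyl-3-(4,4,5,5-tetramethyl-1,3,2-dioxaborolan-2-yl)indole F1. In parallel, commercial methyl 1H-pyrrole-2-carboxylate (COC(=O)c1ccc[nH]1) would be acetylated at its free α-position under Vilsmeier–Haack conditions (N,N-dimethylacetamide, POCl3, 1,2-dichloroethane, then aqueous NaOAc). This gives methyl 5-acetyl-1H-pyrrole-2-carboxylate F2. Bromination at the two remaining ring positions (NBS, 2.2 equiv, DMF) then gives methyl 5-acetyl-3,4-dibromo-1H-pyrrole-2-carboxylate F3. Twofold coupling of F3 with F1 (Pd(PPh3)4, K2CO3, dioxane–water, 90 °C) should give 14, after which step 8 follows unchanged.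

Step 7. Acylation may stray to the benzenoid rings of the sulfonylindoles. The tert-butyl cation released from Boc may alkylate the substrate. Protodesilylation may also outpace acylation and leave a sluggish substrate.

The fallback replaces electrophilic acylation by cross-coupling with an acetyl equivalent. It sets out from 12 and comes back at 14. Ipso-iododesilylation of 12 (ICl, CH2Cl2, −78 to 0 °C) should give methyl 1-(tert-butoxycarbonyl)-5-iodo-3,4-bis(1-tosylindol-3-yl)pyrrole-2-carboxylate F4. Stille coupling with tributyl(1-ethoxyvinyl)stannane (PdCl2(PPh3)2, toluene, 100 °C) should give methyl 1-(tert-butoxycarbonyl)-5-(1-ethoxyvinyl)-3,4-bis(1-tosylindol-3-yl)pyrrole-2-carboxylate F5. Wet trifluoroacetic acid in CH2Cl2 then hydrolyses the enol ether and removes Boc in one operation to give 14.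

Step 3. Poor geometric selectivity in the tautomerisation, or interconversion of the two isomers on handling, would deprive the key step of the isomer it needs. The other isomer presents the ester and not the carbamate to palladium.

The fallback removes the tetrasubstituted alkene from the plan and brings in the C3 indole after ring formation. It sets out from 11 and comes back at 14. Commercial methyl 2-(tert-butoxycarbonylamino)acrylate (C=C(NC(=O)OC(C)(C)C)C(=O)OC) is treated with NIS and then Et3N to give methyl (Z)-2-(tert-butoxycarbonylamino)-3-iodoacrylate F6, the substrate type on which the annulation is established. Annulation of F6 with 11 under the conditions of step 6 should give methyl 1-(tert-butoxycarbonyl)-4-(1-tosylindol-3-yl)-5-(trimethylsilyl)pyrrole-2-carboxylate F7. AcCl/AlCl3 as in step 7 should give methyl 5-acetyl-4-(1-tosylindol-3-yl)-1H-pyrrole-2-carboxylate F8. NBS in DMF brominates the last free pyrrole position to give methyl 5-acetyl-3-bromo-4-(1-tosylindol-3-yl)-1H-pyrrole-2-carboxylate F9. Suzuki–Miyaura coupling of F9 (Pd(PPh3)4, K2CO3, dioxane–water, 90 °C) with the boronate F1, made from 9 as described for step 6, should give 14.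

Further compounds
F1 | step 6 | 1-tosyl-3-(4,4,5,5-tetramethyl-1,3,2-dioxaborolan-2-yl)indole | Cc1ccc(cc1)S(=O)(=O)n1cc(B2OC(C)(C)C(C)(C)O2)c2ccccc12
F2 | step 6 | methyl 5-acetyl-1H-pyrrole-2-carboxylate | COC(=O)c1ccc(C(C)=O)[nH]1
F3 | step 6 | methyl 5-acetyl-3,4-dibromo-1H-pyrrole-2-carboxylate | COC(=O)c1[nH]c(C(C)=O)c(Br)c1Br
F4 | step 7 | methyl 1-(tert-butoxycarbonyl)-5-iodo-3,4-bis(1-tosylindol-3-yl)pyrrole-2-carboxylate | COC(=O)c1n(C(=O)OC(C)(C)C)c(I)c(-c2cn(S(=O)(=O)c3ccc(C)cc3)c3ccccc23)c1-c1cn(S(=O)(=O)c2ccc(C)cc2)c2ccccc12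
F5 | step 7 | methyl 1-(tert-butoxycarbonyl)-5-(1-ethoxyvinyl)-3,4-bis(1-tosylindol-3-yl)pyrrole-2-carboxylate | CCOC(=C)c1c(-c2cn(S(=O)(=O)c3ccc(C)cc3)c3ccccc23)c(-c2cn(S(=O)(=O)c3ccc(C)cc3)c3ccccc23)c(C(=O)OC)n1C(=O)OC(C)(C)C
F6 | step 3 | methyl (Z)-2-(tert-butoxycarbonylamino)-3-iodoacrylate | COC(=O)/C(NC(=O)OC(C)(C)C)=C/I
F7 | step 3 | methyl 1-(tert-butoxycarbonyl)-4-(1-tosylindol-3-yl)-5-(trimethylsilyl)pyrrole-2-carboxylate | COC(=O)c1cc(-c2cn(S(=O)(=O)c3ccc(C)cc3)c3ccccc23)c([Si](C)(C)C)n1C(=O)OC(C)(C)C
F8 | step 3 | methyl 5-acetyl-4-(1-tosylindol-3-yl)-1H-pyrrole-2-carboxylate | COC(=O)c1cc(-c2cn(S(=O)(=O)c3ccc(C)cc3)c3ccccc23)c(C(C)=O)[nH]1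
F9 | step 3 | methyl 5-acetyl-3-bromo-4-(1-tosylindol-3-yl)-1H-pyrrole-2-carboxylate | COC(=O)c1[nH]c(C(C)=O)c(-c2cn(S(=O)(=O)c3ccc(C)cc3)c3ccccc23)c1Br
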